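**Plan**

Numbering is that of cyclohepta[b]furan: O1, C2(=O), C3(=CH2), C3a, C4=C5(Me), C6 (side chain, carbinol carbon C1′), C7(Me), C8, C8a.
Retrosynthesis cuts, in this order: the two ester C–O bonds; C3=CH2 (back to C3–CH2OSi) and C2=O (back to a C2 acetal); C6–C1′ with shift of C4=C5 back to a C4 allyl ether; then C2–C3 and C3a–C8a together.
Enabling feature: C8a (lactone oxygen) and C3a are vicinal, and C4, on the other side of C3a in the seven-membered ring, is trigonal and can be a ketone. The unit O1–C2–C3–C3a–C8a fused to a cycloheptan-4-one is the product pattern of a ring-enlarging Prins–pinacol reaction, so the seven-membered ring can come from a cyclohexane-1,2-diol whose C1–C2 bond is cleaved.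
Forward: 4-methylcyclohexanone → 1-alkenylcyclohexane-1,2-diol → one operation closes the oxacycle and enlarges the carbocycle from six to seven members → C5 methyl and C5=C6 are added at the new ketone → the C4 oxygen relays the side chain to C6 and leaves C4=C5 → esters, lactone carbonyl, exocyclic methylene.
Stereochemistry: C8a and C7 from an L-proline desymmetrising α-aminoxylation; C3a from the cis-selective 1,2-shift; temporary C4–OH from convex-face hydride delivery; C6 by suprafacial transfer from C4–O and C1′ from the erythro-selective [2,3]-Wittig transition state; the angelate enters as the intact Z acid.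
Helpers and their removal: C4 ketone (becomes C4=C5), propenyl on C2 (→ CO2H → OMe → C=O), CH2OSi on C3 (→ =CH2).

Key step: step 4

Remark: C1 of 7, 8 and 10 and C2/C3 of the tetrahydrofuran ring in 11–31 are temporary stereocentres that later become trigonal; they are carried as mixtures and left open in names and SMILES.
Remark: 3 is taken as a catalogue compound; otherwise it is one silylation away from propargyl alcohol.

**Route**

Step 1
Reactants: 1 4-methylcyclohexanone
Product: 2 (2R,4S)-4-methyl-2-[(phenylamino)oxy]cyclohexan-1-one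
Conditions: PhNO (slow addition), L-proline (10 mol %), DMF, 0 °C
Reagents that add atoms: nitrosobenzene O=Nc1ccccc1
Why: In this proline enamine α-aminoxylation the enamine attacks the oxygen of PhN=O on the face fixed by the carboxylic acid hydrogen bond, which should set C2 as R, and axial attack on the enamine that has the 4-methyl group equatorial should place the new C–O bond trans to the methyl group (4S), so the ketone is desymmetrised.

Step 2
Reactants: 3 tert-butyl(diphenyl)(prop-2-yn-1-yloxy)silane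
Product: 5 tert-butyl{[(2E)-3-iodoprop-2-en-1-yl]oxy}diphenylsilane, via alkenylzirconocene chloride 4 (not isolated)
Conditions: Cp2Zr(H)Cl, THF, rt; then I2, 0 °C
Reagents that add atoms: iodine II
Why: Hydrozirconation adds Zr–H syn and anti-Markovnikov to the terminal alkyne and iodinolysis proceeds with retention, so only the E iodoalkene should form.

Step 3
Reactants: 2 (2R,4S)-4-methyl-2-[(phenylamino)oxy]cyclohexan-1-one; 5 tert-butyl{[(2E)-3-iodoprop-2-en-1-yl]oxy}diphenylsilane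
Product: 8 (2R,4S)-1-[(1E)-3-{[tert-butyl(diphenyl)silyl]oxy}prop-1-en-1-yl]-4-methylcyclohexane-1,2-diol, via alkenyllithium 6 (not isolated), via anilinooxy alcohol 7 (not isolated)
Conditions: 5 (2.4 equiv), t-BuLi (4.8 equiv), Et2O, −78 °C; then 2, THF, −78 °C; then AcOH, Zn dust, THF/H2O, rt
Reagents that add atoms: none
Why: Iodine–lithium exchange, 1,2-addition of the alkenyllithium to the ketone (one equivalent is spent on the N–H) and reductive N–O cleavage by Zn/AcOH should give the diol, and the new tertiary carbinol centre needs no control because it becomes the C4 carbonyl carbon in step 4.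

Step 4
Reactants: 8 (2R,4S)-1-[(1E)-3-{[tert-butyl(diphenyl)silyl]oxy}prop-1-en-1-yl]-4-methylcyclohexane-1,2-diol; 9 (E)-but-2-enal
Product: 11 (3aR,7S,8aR)-3-({[tert-butyl(diphenyl)silyl]oxy}methyl)-7-methyl-2-[(1E)-prop-1-en-1-yl]octahydro-4H-cyclohepta[b]furan-4-one, via dioxolane acetal 10 (not isolated)
Conditions: TsOH·H2O (5 mol %), MgSO4, CH2Cl2, −20 °C → rt; then SnCl4 (0.25 equiv), CH2Cl2, −78 → −20 °C
Reagents that add atoms: none
Why: SnCl4 opens acetal 10 at the tertiary oxygen to give the E alkenyl oxocarbenium ion on the secondary oxygen, and the distal alkene carbon attacks its carbon in a chair-like 6-endo-trig Prins cyclisation (first new bond, furan C2–C3), leaving a tetrahydropyranyl cation whose charge sits next to the tin-bound tertiary carbinol. A pinacol 1,2-shift of the oxygen-bearing ring carbon to that cation (second new bond, C3a–C8a) contracts the oxacycle to the tetrahydrofuran, cleaves the old cyclohexane C1–C2 bond so that the carbocycle grows from six to seven members, and releases the C4 ketone; an oxonia-Cope/aldol course would join the same atoms. The closest known reaction type is the SnCl4-promoted ring-enlarging Prins–pinacol tetrahydrofuran annulation of acetals of 1-alkenylcycloalkane-1,2-diols, which is known with enal-derived acetals and with 1,2-disubstituted alkenes. The oxacycle therefore closes 6-endo-trig and becomes five-membered by ring contraction, while the seven-membered ring is not closed by a cyclisation but arises by one-carbon ring enlargement. C8a migrates with retention and keeps the configuration set in step 1, the new centre C3a is forced cis to the C8a–O bond because the migrating carbon is delivered on the face held by the two-atom O–C tether, C7 is untouched, and the C2/C3 centres that follow from the chair transition state are erased later. The step needs migration of the oxygenated carbon (not of the ring CH2) and Prins capture ahead of ionisation of the tertiary allylic C–O bond: the first is secured because only the cyclohexane C1–C2 bond lies in the new ring and is aligned with the vacant p orbital, the second because tin holds the tertiary oxygen as an alkoxide and the allylic CH2OSi group disfavours an allyl cation.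

Step 5
Reactants: 11 (3aR,7S,8aR)-3-({[tert-butyl(diphenyl)silyl]oxy}methyl)-7-methyl-2-[(1E)-prop-1-en-1-yl]octahydro-4H-cyclohepta[b]furan-4-one
Product: 12 (3aR,7S,8aR)-3-({[tert-butyl(diphenyl)silyl]oxy}methyl)-7-methyl-4-oxooctahydro-2H-cyclohepta[b]furan-2-carboxylic acid
Conditions: RuCl3·3H2O (3 mol %), NaIO4, EtOAc/MeCN/H2O, rt
Reagents that add atoms: sodium periodate [Na+].[O-]I(=O)(=O)=O; water O
Why: Oxidative alkene cleavage by RuO4 formed in situ should convert the propenyl group, the only alkene present, into the carboxylic acid and leave the ketone, the ring ether and the silyl ether alone.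

Step 6
Reactants: 12 (3aR,7S,8aR)-3-({[tert-butyl(diphenyl)silyl]oxy}methyl)-7-methyl-4-oxooctahydro-2H-cyclohepta[b]furan-2-carboxylic acid
Product: 13 (3aR,7S,8aR)-3-({[tert-butyl(diphenyl)silyl]oxy}methyl)-2-methoxy-7-methyloctahydro-4H-cyclohepta[b]furan-4-one
Conditions: constant-current electrolysis, graphite anode, MeOH, Et3N (10 mol %), rt
Reagents that add atoms: methanol CO
Why: In this Hofer–Moest anodic decarboxylation the α-alkoxy carboxylate loses CO2 and a second electron to give the ring oxocarbenium ion, which methanol should trap as the base-stable methyl acetal (the anomers converge later).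

Step 7
Reactants: 13 (3aR,7S,8aR)-3-({[tert-butyl(diphenyl)silyl]oxy}methyl)-2-methoxy-7-methyloctahydro-4H-cyclohepta[b]furan-4-one
Product: 17 (3aR,7S,8aR)-3-({[tert-butyl(diphenyl)silyl]oxy}methyl)-2-methoxy-7-methyl-5-methylideneoctahydro-4H-cyclohepta[b]furan-4-one, via lithium enolate 14 (not isolated), via Mannich base 15 (not isolated), via ammonium iodide 16 (not isolated)
Conditions: LiN(iPr)2, THF, −78 °C; then (CH2=NMe2)I, −78 °C → rt; then MeI, CH2Cl2, rt; then NaHCO3 (aq), rt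
Reagents that add atoms: Eschenmoser's salt (N,N-dimethylmethyleneiminium iodide) C=[N+](C)C.[I-]
Why: Kinetic deprotonation should occur at the C5 methylene and not at the C3a methine, and the Mannich reaction followed by quaternisation and E1cB loss of trimethylamine should give the α-methylene ketone.

Step 8
Reactants: 17 (3aR,7S,8aR)-3-({[tert-butyl(diphenyl)silyl]oxy}methyl)-2-methoxy-7-methyl-5-methylideneoctahydro-4H-cyclohepta[b]furan-4-one
Product: 18 (3aR,7R,8aR)-3-({[tert-butyl(diphenyl)silyl]oxy}methyl)-2-methoxy-5,7-dimethyl-2,3,3a,7,8,8a-hexahydro-4H-cyclohepta[b]furan-4-one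
Conditions: RhCl3·3H2O (5 mol %), MeOH, 65 °C
Reagents that add atoms: none
Why: RhCl3-catalysed alkene isomerisation (metal hydride addition–elimination) should move the exocyclic double bond into the ring to the more substituted conjugated enone, and MeOH as solvent makes any acetal exchange degenerate.

Step 9
Reactants: 18 (3aR,7R,8aR)-3-({[tert-butyl(diphenyl)silyl]oxy}methyl)-2-methoxy-5,7-dimethyl-2,3,3a,7,8,8a-hexahydro-4H-cyclohepta[b]furan-4-one
Product: 19 (3aS,4R,7R,8aR)-3-({[tert-butyl(diphenyl)silyl]oxy}methyl)-2-methoxy-5,7-dimethyl-3,3a,4,7,8,8a-hexahydro-2H-cyclohepta[b]furan-4-ol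
Conditions: NaBH4, CeCl3·7H2O, MeOH, −78 °C
Reagents that add atoms: none
Why: In this Luche 1,2-reduction hydride should add to the C4 carbonyl from the convex face of the cis-fused bicycle (the face of the C3a and C8a hydrogens), which places the new C4–O bond cis to the C3a–C3 bond (4R).

Step 10
Reactants: 19 (3aS,4R,7R,8aR)-3-({[tert-butyl(diphenyl)silyl]oxy}methyl)-2-methoxy-5,7-dimethyl-3,3a,4,7,8,8a-hexahydro-2H-cyclohepta[b]furan-4-ol
Product: 20 (3aR,4R,7R,8aR)-4-(allyloxy)-3-({[tert-butyl(diphenyl)silyl]oxy}methyl)-2-methoxy-5,7-dimethyl-3,3a,4,7,8,8a-hexahydro-2H-cyclohepta[b]furan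
Conditions: NaH, allyl bromide, Bu4NI (cat.), THF/DMF, 0 °C → rt
Reagents that add atoms: allyl bromide C=CCBr
Why: Williamson etherification of the secondary allylic alkoxide with a reactive primary halide touches no stereocentre.

Step 11
Reactants: 20 (3aR,4R,7R,8aR)-4-(allyloxy)-3-({[tert-butyl(diphenyl)silyl]oxy}methyl)-2-methoxy-5,7-dimethyl-3,3a,4,7,8,8a-hexahydro-2H-cyclohepta[b]furan
Product: 22 (1S)-1-[(3aR,6S,7R,8aR)-3-({[tert-butyl(diphenyl)silyl]oxy}methyl)-2-methoxy-5,7-dimethyl-3,3a,6,7,8,8a-hexahydro-2H-cyclohepta[b]furan-6-yl]prop-2-en-1-ol, via lithiated ether 21 (not isolated)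
Conditions: n-BuLi, THF, −78 → −30 °C; then H2O
Reagents that add atoms: none
Why: In this [2,3]-Wittig rearrangement lithiation at the unsubstituted allyl CH2 and a suprafacial shift through the five-membered envelope transition state should form C6–C1′ on the face that carried the oxygen (trans to the C7 methyl group, 6S), move the double bond to C4=C5, and give the erythro arrangement (1′S) because the ring makes the migration terminus a Z-type alkene.

Step 12
Reactants: 22 (1S)-1-[(3aR,6S,7R,8aR)-3-({[tert-butyl(diphenyl)silyl]oxy}methyl)-2-methoxy-5,7-dimethyl-3,3a,6,7,8,8a-hexahydro-2H-cyclohepta[b]furan-6-yl]prop-2-en-1-ol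
Product: 24 (3S)-3-[(3aR,6S,7R,8aR)-3-({[tert-butyl(diphenyl)silyl]oxy}methyl)-2-methoxy-5,7-dimethyl-3,3a,6,7,8,8a-hexahydro-2H-cyclohepta[b]furan-6-yl]propane-1,3-diol, via alkylborane 23 (not isolated)
Conditions: 9-BBN (3 equiv), THF, 0 °C → rt; then NaOH (aq), H2O2, 0 °C
Reagents that add atoms: hydrogen peroxide OO
Why: Hydroboration–oxidation with 9-BBN is anti-Markovnikov and should select the monosubstituted alkene over the trisubstituted ring alkene, giving the 1,3-diol without touching a stereocentre.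

Step 13
Reactants: 24 (3S)-3-[(3aR,6S,7R,8aR)-3-({[tert-butyl(diphenyl)silyl]oxy}methyl)-2-methoxy-5,7-dimethyl-3,3a,6,7,8,8a-hexahydro-2H-cyclohepta[b]furan-6-yl]propane-1,3-diol
Product: 25 (3S)-3-[(3aR,6S,7R,8aR)-3-({[tert-butyl(diphenyl)silyl]oxy}methyl)-2-methoxy-5,7-dimethyl-3,3a,6,7,8,8a-hexahydro-2H-cyclohepta[b]furan-6-yl]-3-hydroxypropyl acetate
Conditions: AcCl (1.1 equiv), 2,4,6-collidine, CH2Cl2, −78 °C
Reagents that add atoms: acetyl chloride CC(Cl)=O
Why: Low-temperature acylation with AcCl and a hindered pyridine base should distinguish the primary hydroxyl group from the hindered secondary one.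

Step 14
Reactants: 25 (3S)-3-[(3aR,6S,7R,8aR)-3-({[tert-butyl(diphenyl)silyl]oxy}methyl)-2-methoxy-5,7-dimethyl-3,3a,6,7,8,8a-hexahydro-2H-cyclohepta[b]furan-6-yl]-3-hydroxypropyl acetate; 26 angelic acid [(2Z)-2-methylbut-2-enoic acid]
Product: 28 (1S)-3-(acetyloxy)-1-[(3aR,6S,7R,8aR)-3-({[tert-butyl(diphenyl)silyl]oxy}methyl)-2-methoxy-5,7-dimethyl-3,3a,6,7,8,8a-hexahydro-2H-cyclohepta[b]furan-6-yl]propyl (2Z)-2-methylbut-2-enoate, via mixed anhydride 27 (not isolated)
Conditions: 26, 2,4,6-trichlorobenzoyl chloride, Et3N, toluene, rt; then 25, 80 °C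
Reagents that add atoms: none
Why: Yamaguchi-type esterification through the mixed anhydride, run without DMAP, should acylate the secondary alcohol at the less hindered angeloyl carbonyl and avoid Z to E isomerisation of the angelate.

Step 15
Reactants: 28 (1S)-3-(acetyloxy)-1-[(3aR,6S,7R,8aR)-3-({[tert-butyl(diphenyl)silyl]oxy}methyl)-2-methoxy-5,7-dimethyl-3,3a,6,7,8,8a-hexahydro-2H-cyclohepta[b]furan-6-yl]propyl (2Z)-2-methylbut-2-enoate
Product: 29 (1S)-3-(acetyloxy)-1-[(3aR,6S,7R,8aR)-3-({[tert-butyl(diphenyl)silyl]oxy}methyl)-5,7-dimethyl-2-oxo-3,3a,6,7,8,8a-hexahydro-2H-cyclohepta[b]furan-6-yl]propyl (2Z)-2-methylbut-2-enoate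
Conditions: CrO3, H2SO4 (aq), acetone, 0 °C
Reagents that add atoms: water O
Why: Jones oxidation should hydrolyse the methyl acetal to the lactol and oxidise it to the γ-lactone, while the esters, the silyl ether and the trisubstituted alkene are expected to survive a short exposure at 0 °C.

Step 16
Reactants: 29 (1S)-3-(acetyloxy)-1-[(3aR,6S,7R,8aR)-3-({[tert-butyl(diphenyl)silyl]oxy}methyl)-5,7-dimethyl-2-oxo-3,3a,6,7,8,8a-hexahydro-2H-cyclohepta[b]furan-6-yl]propyl (2Z)-2-methylbut-2-enoate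
Product: 30 (1S)-3-(acetyloxy)-1-[(3aR,6S,7R,8aR)-3-(hydroxymethyl)-5,7-dimethyl-2-oxo-3,3a,6,7,8,8a-hexahydro-2H-cyclohepta[b]furan-6-yl]propyl (2Z)-2-methylbut-2-enoate
Conditions: HF·pyridine, pyridine, THF, 0 °C → rt
Reagents that add atoms: none
Why: Buffered fluoride desilylation should free the primary alcohol without cleaving the esters or the lactone.

Step 17
Reactants: 30 (1S)-3-(acetyloxy)-1-[(3aR,6S,7R,8aR)-3-(hydroxymethyl)-5,7-dimethyl-2-oxo-3,3a,6,7,8,8a-hexahydro-2H-cyclohepta[b]furan-6-yl]propyl (2Z)-2-methylbut-2-enoate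
Product: 32 (1S)-3-(acetyloxy)-1-[(3aR,6S,7R,8aR)-5,7-dimethyl-3-methylidene-2-oxo-3,3a,6,7,8,8a-hexahydro-2H-cyclohepta[b]furan-6-yl]propyl (2Z)-2-methylbut-2-enoate, via mesylate 31 (not isolated)
Conditions: MsCl, Et3N, CH2Cl2, 0 °C; then DBU, 0 °C → rt
Reagents that add atoms: none
Why: Mesylation followed by E1cB β-elimination of the β-sulfonyloxy lactone should give the α-methylene lactone from either C3 epimer under conditions mild enough for the acetate and the angelate.

**Compound list**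

1 | 4-methylcyclohexanone | CC1CCC(=O)CC1 | starting material
2 | (2R,4S)-4-methyl-2-[(phenylamino)oxy]cyclohexan-1-one | O=C1[C@H](ONc2ccccc2)C[C@@H](C)CC1 | intermediate
3 | tert-butyl(diphenyl)(prop-2-yn-1-yloxy)silane | C#CCO[Si](c1ccccc1)(c1ccccc1)C(C)(C)C | starting material
4 | chlorobis(cyclopentadienyl)[(1E)-3-{[tert-butyl(diphenyl)silyl]oxy}prop-1-en-1-yl]zirconium | Cl[Zr](/C=C/CO[Si](c1ccccc1)(c1ccccc1)C(C)(C)C)(C1C=CC=C1)C1C=CC=C1 | intermediate
5 | tert-butyl{[(2E)-3-iodoprop-2-en-1-yl]oxy}diphenylsilane | I/C=C/CO[Si](c1ccccc1)(c1ccccc1)C(C)(C)C | intermediate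
6 | [(1E)-3-{[tert-butyl(diphenyl)silyl]oxy}prop-1-en-1-yl]lithium | [Li]/C=C/CO[Si](c1ccccc1)(c1ccccc1)C(C)(C)C | intermediate
7 | (2R,4S)-1-[(1E)-3-{[tert-butyl(diphenyl)silyl]oxy}prop-1-en-1-yl]-4-methyl-2-[(phenylamino)oxy]cyclohexan-1-ol (C1 epimers) | OC1(/C=C/CO[Si](c2ccccc2)(c3ccccc3)C(C)(C)C)[C@H](ONc4ccccc4)C[C@@H](C)CC1 | intermediate
8 | (2R,4S)-1-[(1E)-3-{[tert-butyl(diphenyl)silyl]oxy}prop-1-en-1-yl]-4-methylcyclohexane-1,2-diol (C1 epimers) | OC1(/C=C/CO[Si](c2ccccc2)(c3ccccc3)C(C)(C)C)[C@H](O)C[C@@H](C)CC1 | intermediate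
9 | (E)-but-2-enal (crotonaldehyde) | C/C=C/C=O | starting material
10 | (3aR,5S)-7a-[(1E)-3-{[tert-butyl(diphenyl)silyl]oxy}prop-1-en-1-yl]-5-methyl-2-[(1E)-prop-1-en-1-yl]hexahydro-1,3-benzodioxole (acetal of 8) | C/C=C/C3OC1(/C=C/CO[Si](c4ccccc4)(c5ccccc5)C(C)(C)C)[C@H](O3)C[C@@H](C)CC1 | intermediate
11 | (3aR,7S,8aR)-3-({[tert-butyl(diphenyl)silyl]oxy}methyl)-7-methyl-2-[(1E)-prop-1-en-1-yl]octahydro-4H-cyclohepta[b]furan-4-one | C1(CO[Si](c3ccccc3)(c4ccccc4)C(C)(C)C)C(/C=C/C)O[C@@H]2C[C@@H](C)CCC(=O)[C@H]12 | intermediate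
12 | (3aR,7S,8aR)-3-({[tert-butyl(diphenyl)silyl]oxy}methyl)-7-methyl-4-oxooctahydro-2H-cyclohepta[b]furan-2-carboxylic acid | C1(CO[Si](c3ccccc3)(c4ccccc4)C(C)(C)C)C(C(=O)O)O[C@@H]2C[C@@H](C)CCC(=O)[C@H]12 | intermediate
13 | (3aR,7S,8aR)-3-({[tert-butyl(diphenyl)silyl]oxy}methyl)-2-methoxy-7-methyloctahydro-4H-cyclohepta[b]furan-4-one | C1(CO[Si](c3ccccc3)(c4ccccc4)C(C)(C)C)C(OC)O[C@@H]2C[C@@H](C)CCC(=O)[C@H]12 | intermediate
14 | lithium enolate of 13 (C4–OLi, C4=C5) | C1(CO[Si](c3ccccc3)(c4ccccc4)C(C)(C)C)C(OC)O[C@@H]2C[C@@H](C)CC=C(O[Li])[C@H]12 | intermediate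
15 | 5-[(dimethylamino)methyl] derivative of 13 (Mannich base) | C1(CO[Si](c3ccccc3)(c4ccccc4)C(C)(C)C)C(OC)O[C@@H]2C[C@@H](C)CC(CN(C)C)C(=O)[C@H]12 | intermediate
16 | 5-[(trimethylammonio)methyl] derivative of 13, iodide | C1(CO[Si](c3ccccc3)(c4ccccc4)C(C)(C)C)C(OC)O[C@@H]2C[C@@H](C)CC(C[N+](C)(C)C)C(=O)[C@H]12.[I-] | intermediate
17 | (3aR,7S,8aR)-3-({[tert-butyl(diphenyl)silyl]oxy}methyl)-2-methoxy-7-methyl-5-methylideneoctahydro-4H-cyclohepta[b]furan-4-one | C1(CO[Si](c3ccccc3)(c4ccccc4)C(C)(C)C)C(OC)O[C@@H]2C[C@@H](C)CC(=C)C(=O)[C@H]12 | intermediate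
18 | (3aR,7R,8aR)-3-({[tert-butyl(diphenyl)silyl]oxy}methyl)-2-methoxy-5,7-dimethyl-2,3,3a,7,8,8a-hexahydro-4H-cyclohepta[b]furan-4-one | C1(CO[Si](c3ccccc3)(c4ccccc4)C(C)(C)C)C(OC)O[C@@H]2C[C@@H](C)C=C(C)C(=O)[C@H]12 | intermediate
19 | (3aS,4R,7R,8aR)-3-({[tert-butyl(diphenyl)silyl]oxy}methyl)-2-methoxy-5,7-dimethyl-3,3a,4,7,8,8a-hexahydro-2H-cyclohepta[b]furan-4-ol | C1(CO[Si](c3ccccc3)(c4ccccc4)C(C)(C)C)C(OC)O[C@@H]2C[C@@H](C)C=C(C)[C@H](O)[C@H]12 | intermediate
20 | (3aR,4R,7R,8aR)-4-(allyloxy)-3-({[tert-butyl(diphenyl)silyl]oxy}methyl)-2-methoxy-5,7-dimethyl-3,3a,4,7,8,8a-hexahydro-2H-cyclohepta[b]furan | C1(CO[Si](c3ccccc3)(c4ccccc4)C(C)(C)C)C(OC)O[C@@H]2C[C@@H](C)C=C(C)[C@H](OCC=C)[C@H]12 | intermediate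
21 | α-lithiated allyl ether of 20 (lithium on the OCH carbon of the allyl group) | C1(CO[Si](c3ccccc3)(c4ccccc4)C(C)(C)C)C(OC)O[C@@H]2C[C@@H](C)C=C(C)[C@H](OC([Li])C=C)[C@H]12 | intermediate
22 | (1S)-1-[(3aR,6S,7R,8aR)-3-({[tert-butyl(diphenyl)silyl]oxy}methyl)-2-methoxy-5,7-dimethyl-3,3a,6,7,8,8a-hexahydro-2H-cyclohepta[b]furan-6-yl]prop-2-en-1-ol | C1(CO[Si](c3ccccc3)(c4ccccc4)C(C)(C)C)C(OC)O[C@@H]2C[C@@H](C)[C@H]([C@H](C=C)O)C(C)=C[C@H]12 | intermediate
23 | bis(9-borabicyclo[3.3.1]nonan-9-yl) adduct of 22 (B on the terminal carbon and on the carbinol oxygen) | C1(CO[Si](c3ccccc3)(c4ccccc4)C(C)(C)C)C(OC)O[C@@H]2C[C@@H](C)[C@H]([C@H](CCB5C6CCCC5CCC6)OB5C6CCCC5CCC6)C(C)=C[C@H]12 | intermediate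
24 | (3S)-3-[(3aR,6S,7R,8aR)-3-({[tert-butyl(diphenyl)silyl]oxy}methyl)-2-methoxy-5,7-dimethyl-3,3a,6,7,8,8a-hexahydro-2H-cyclohepta[b]furan-6-yl]propane-1,3-diol | C1(CO[Si](c3ccccc3)(c4ccccc4)C(C)(C)C)C(OC)O[C@@H]2C[C@@H](C)[C@H]([C@H](CCO)O)C(C)=C[C@H]12 | intermediate
25 | (3S)-3-[(3aR,6S,7R,8aR)-3-({[tert-butyl(diphenyl)silyl]oxy}methyl)-2-methoxy-5,7-dimethyl-3,3a,6,7,8,8a-hexahydro-2H-cyclohepta[b]furan-6-yl]-3-hydroxypropyl acetate | C1(CO[Si](c3ccccc3)(c4ccccc4)C(C)(C)C)C(OC)O[C@@H]2C[C@@H](C)[C@H]([C@H](CCOC(C)=O)O)C(C)=C[C@H]12 | intermediate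
26 | angelic acid, (2Z)-2-methylbut-2-enoic acid | C/C=C(/C)C(=O)O | starting material
27 | (2Z)-2-methylbut-2-enoic 2,4,6-trichlorobenzoic anhydride | C/C=C(/C)C(=O)OC(=O)c1c(Cl)cc(Cl)cc1Cl | intermediate
28 | (1S)-3-(acetyloxy)-1-[(3aR,6S,7R,8aR)-3-({[tert-butyl(diphenyl)silyl]oxy}methyl)-2-methoxy-5,7-dimethyl-3,3a,6,7,8,8a-hexahydro-2H-cyclohepta[b]furan-6-yl]propyl (2Z)-2-methylbut-2-enoate | C1(CO[Si](c3ccccc3)(c4ccccc4)C(C)(C)C)C(OC)O[C@@H]2C[C@@H](C)[C@H]([C@H](CCOC(C)=O)OC(=O)/C(C)=C\C)C(C)=C[C@H]12 | intermediate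
29 | (1S)-3-(acetyloxy)-1-[(3aR,6S,7R,8aR)-3-({[tert-butyl(diphenyl)silyl]oxy}methyl)-5,7-dimethyl-2-oxo-3,3a,6,7,8,8a-hexahydro-2H-cyclohepta[b]furan-6-yl]propyl (2Z)-2-methylbut-2-enoate | C1(CO[Si](c3ccccc3)(c4ccccc4)C(C)(C)C)C(=O)O[C@@H]2C[C@@H](C)[C@H]([C@H](CCOC(C)=O)OC(=O)/C(C)=C\C)C(C)=C[C@H]12 | intermediate
30 | (1S)-3-(acetyloxy)-1-[(3aR,6S,7R,8aR)-3-(hydroxymethyl)-5,7-dimethyl-2-oxo-3,3a,6,7,8,8a-hexahydro-2H-cyclohepta[b]furan-6-yl]propyl (2Z)-2-methylbut-2-enoate | C1(CO)C(=O)O[C@@H]2C[C@@H](C)[C@H]([C@H](CCOC(C)=O)OC(=O)/C(C)=C\C)C(C)=C[C@H]12 | intermediate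
31 | methanesulfonate of 30 (on the C3 hydroxymethyl group) | C1(COS(C)(=O)=O)C(=O)O[C@@H]2C[C@@H](C)[C@H]([C@H](CCOC(C)=O)OC(=O)/C(C)=C\C)C(C)=C[C@H]12 | intermediate
32 | (1S)-3-(acetyloxy)-1-[(3aR,6S,7R,8aR)-5,7-dimethyl-3-methylidene-2-oxo-3,3a,6,7,8,8a-hexahydro-2H-cyclohepta[b]furan-6-yl]propyl (2Z)-2-methylbut-2-enoate (CNP0163960.1) | C=C1C(=O)O[C@@H]2C[C@@H](C)[C@H]([C@H](CCOC(C)=O)OC(=O)/C(C)=C\C)C(C)=C[C@H]12 | target

**Step count and risks**

Total step count: 17. Longest linear sequence: 16 steps (1 → 32 through steps 1 and 3 to 17; step 2 is a one-step branch).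

Most likely to fail, in this order:

Step 4. The conjugated alkenyl oxocarbenium ion may be too stabilised for capture by the inductively deactivated alkene, so that ionisation of the tertiary allylic C–O bond or oligomerisation of the cation outruns the Prins step. The fallback sets out from 8 and comes back at 12. It uses the saturated, more electrophilic cation from (benzyloxy)acetaldehyde and unveils the carboxyl group by hydrogenolysis and alcohol oxidation instead of alkene cleavage. Diol 8 and (benzyloxy)acetaldehyde (TsOH·H2O cat., MgSO4, CH2Cl2) should give the benzyloxymethyl dioxolane acetal F1, which SnCl4 (−78 → −20 °C) should rearrange to the 2-(benzyloxymethyl) ketone F2. Hydrogenolysis (H2, Pd/C, EtOAc; no alkene is present at this stage) should give the 2-(hydroxymethyl) ketone F3. Oxidation with TEMPO (cat.), NaOCl (cat.) and NaClO2 in MeCN/phosphate buffer should then give acid 12.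

Step 11. Lithiation may occur at the ring C4–H instead of the allyl CH2, a [1,2]-shift may compete, or the erythro preference may erode. The fallback sets out from 19 and comes back at 22. It moves the anion-stabilising group from a vinyl to a silylalkynyl group, so that lithiation is unambiguous and the rearrangement runs at −78 °C, and adds a semihydrogenation. Alcohol 19 with NaH and 3-bromo-1-(trimethylsilyl)prop-1-yne (THF/DMF) should give the silylpropargyl ether F4. n-BuLi (THF, −78 °C) should convert it by [2,3]-Wittig rearrangement into the silylated propargylic alcohol F5. K2CO3 in MeOH should give the terminal alkyne F6, and H2 over Pd/CaCO3 poisoned with Pb(OAc)2 (Lindlar catalyst) with quinoline in EtOAc should give 22.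

Step 8. Under the hot, slightly acidic rhodium conditions the ring-fusion centre C3a (α to the ketone) may epimerise, the β-oxygen at C8a may be eliminated, or the isomerisation may stall. The fallback sets out from 13, bypasses 17 and comes back at 18. It builds the 5-methyl enone by dehydrogenation and cross-coupling instead of methylenation and isomerisation. Ketone 13 with LiN(iPr)2 and Me3SiCl (THF, −78 °C) should give the kinetic trimethylsilyl enol ether F7. Saegusa oxidation with Pd(OAc)2 (1 equiv, MeCN, rt) should give the unsubstituted 5-en-4-one F8. I2 and pyridine in CH2Cl2 should give the 5-iodo enone F9. Stille coupling with Me4Sn (PdCl2(MeCN)2 cat., AsPh3, CuI cat., NMP) should then give 18.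

Further compounds
F1 | step 4 | (3aR,5S)-2-[(benzyloxy)methyl]-7a-[(1E)-3-{[tert-butyl(diphenyl)silyl]oxy}prop-1-en-1-yl]-5-methylhexahydro-1,3-benzodioxole | C(c6ccccc6)OCC3OC1(/C=C/CO[Si](c4ccccc4)(c5ccccc5)C(C)(C)C)[C@H](O3)C[C@@H](C)CC1
F2 | step 4 | (3aR,7S,8aR)-2-[(benzyloxy)methyl]-3-({[tert-butyl(diphenyl)silyl]oxy}methyl)-7-methyloctahydro-4H-cyclohepta[b]furan-4-one | C1(CO[Si](c3ccccc3)(c4ccccc4)C(C)(C)C)C(COCc5ccccc5)O[C@@H]2C[C@@H](C)CCC(=O)[C@H]12
F3 | step 4 | (3aR,7S,8aR)-3-({[tert-butyl(diphenyl)silyl]oxy}methyl)-2-(hydroxymethyl)-7-methyloctahydro-4H-cyclohepta[b]furan-4-one | C1(CO[Si](c3ccccc3)(c4ccccc4)C(C)(C)C)C(CO)O[C@@H]2C[C@@H](C)CCC(=O)[C@H]12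
F4 | step 11 | 3-(trimethylsilyl)prop-2-yn-1-yl ether of 19 | C1(CO[Si](c3ccccc3)(c4ccccc4)C(C)(C)C)C(OC)O[C@@H]2C[C@@H](C)C=C(C)[C@H](OCC#C[Si](C)(C)C)[C@H]12
F5 | step 11 | (1R)-1-[(3aR,6S,7R,8aR)-3-({[tert-butyl(diphenyl)silyl]oxy}methyl)-2-methoxy-5,7-dimethyl-3,3a,6,7,8,8a-hexahydro-2H-cyclohepta[b]furan-6-yl]-3-(trimethylsilyl)prop-2-yn-1-ol | C1(CO[Si](c3ccccc3)(c4ccccc4)C(C)(C)C)C(OC)O[C@@H]2C[C@@H](C)[C@H]([C@H](C#C[Si](C)(C)C)O)C(C)=C[C@H]12
F6 | step 11 | (1R)-1-[(3aR,6S,7R,8aR)-3-({[tert-butyl(diphenyl)silyl]oxy}methyl)-2-methoxy-5,7-dimethyl-3,3a,6,7,8,8a-hexahydro-2H-cyclohepta[b]furan-6-yl]prop-2-yn-1-ol | C1(CO[Si](c3ccccc3)(c4ccccc4)C(C)(C)C)C(OC)O[C@@H]2C[C@@H](C)[C@H]([C@H](C#C)O)C(C)=C[C@H]12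
F7 | step 8 | trimethylsilyl enol ether of 13 (C4–OSiMe3, C4=C5) | C1(CO[Si](c3ccccc3)(c4ccccc4)C(C)(C)C)C(OC)O[C@@H]2C[C@@H](C)CC=C(O[Si](C)(C)C)[C@H]12
F8 | step 8 | (3aR,7R,8aR)-3-({[tert-butyl(diphenyl)silyl]oxy}methyl)-2-methoxy-7-methyl-2,3,3a,7,8,8a-hexahydro-4H-cyclohepta[b]furan-4-one | C1(CO[Si](c3ccccc3)(c4ccccc4)C(C)(C)C)C(OC)O[C@@H]2C[C@@H](C)C=CC(=O)[C@H]12
F9 | step 8 | 5-iodo derivative of F8 | C1(CO[Si](c3ccccc3)(c4ccccc4)C(C)(C)C)C(OC)O[C@@H]2C[C@@H](C)C=C(I)C(=O)[C@H]12
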